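Amounts first: the flask holds 50.0 % of incoming ligand per starting complex charged, so the ligand is the limiting reagent, and no step listed consumes the leaving ligand.

starting complex 0.050 M (in portions, 3); incoming ligand 0.0250 M; leaving ligand 0.100 M; time 6.0 h; the portions of starting complex follow each other after 1.5 min, the first at the start

    complex with one exchanged ⇌ isomer of the product (K1 = 0.47, k1 = 0.0164 min⁻¹)
    starting complex + incoming ligand → leaving ligand + complex with one exchanged (k2 = 0.596 M⁻¹ min⁻¹)
    complex with one exchanged + incoming ligand → leaving ligand + complex with two exchanged (k3 = 1.98 M⁻¹ min⁻¹)

1. how much of the starting complex has reacted by 6.0 h
2. how much complex with one exchanged there is at 6.0 h, in percent of the starting complex charged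
3. how much complex with two exchanged there is at 6.0 h, in percent of the starting complex charged
4. amount of complex with one exchanged if the flask were left three thousand times as long, in percent of the starting complex charged

I reckoned in fractions of the charge. Each starting complex that reacts takes one ligand and each complex with two exchanged takes a second, so in a finished flask the conversion plus the two-exchanged fraction equals x. The pool of complex with one exchanged and isomer is the conversion minus that fraction, so the conversion is the mean of x and the pool. The portions are in after 3.00 min, shorter than the ligand's half-life of 0.388 h by step 2 on the whole charge, so I took them as one charge.

Dividing the rate of step 3 by that of step 2 gives the pool as (m − m^s)/(s − 1), with m the fraction of starting complex left and s the ratio of the two competing steps. I solved this by one substitution from a trial conversion of 33.3 %, in two ways. If no isomer formed, s is k3/k2, 3.32, and the conversion is 33.8 %. If the pair stood at equilibrium throughout, the isomer is out of the ligand's reach, and s becomes the effective selectivity factor, k3/k2 divided by one plus K1, 2.26, with a conversion of 35.6 %.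

The two ways part, and each cheats. The pair's relaxation half-life of 0.225 h is shorter than 0.388 h, but not by enough to call it instant, so I committed to a conversion between the two. That puts the two-exchanged fraction between 14.4 % and 16.2 %. The asked time holds 15.5 ligand half-lives and 26.6 relaxation half-lives, so I took the pair as equilibrated, which puts complex with one exchanged between 11.9 % and 14.4 %, and the same for the long-left flask.

The forecast stood at 35.1 % for the conversion and 14.9 % for complex with two exchanged, and it put complex with one exchanged at 13.7 % at the asked time and 13.7 % in the long-left flask, those two on the ground that the isomerisation “equilibrates within a couple of hours”.

The flask gave 35.1 %, 13.7 %, 14.9 % and 13.7 %, inside my ranges. The conversion stops there through the using up of the incoming ligand: 0 % of it remained at 6.00 h, and a run with the ligand held reached 99.5 % against 35.1 %. In the neighbour flask with 0.085 M of starting complex, x falls to 29.4 %. From a trial of 19.6 %, the same 2.26 gives a conversion of 22.4 %, then 23.1 %, with 6.30 % two-exchanged. That flask gave 22.7 % and 6.75 %.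

Its constants belong to no real substance, and the outcome is calculated.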